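You can misjudge a self-feeding reaction if you take its rate from the lag, where the curve looks like a titration, and carry that rate into a continuous tank.

| flask | starting material | reagent | base | remark | time |
|---|---|---|---|---|---|
| theta | 15 mM | 7.5 mM | 0.30 mM | run made earlier |  |
| alpha | 15 mM | 10 mM | 0.30 mM | run made earlier |  |
| epsilon | 15 mM | 16 mM | 0.30 mM | run made earlier |  |
| zeta | 7.5 mM | 7.5 mM | 0.30 mM | run made earlier |  |
| red | 15 mM | 7.50 mM | 0.300 mM | a single well-mixed tank run continuously and read at steady state, 2.0 min in it on average |  |
| violet | 15 mM | 7.50 mM (fed, over 1.00 min) | 0.300 mM | all but reagent at the start; reagent goes in evenly over 1.00 min, the run ends at 2.0 min | 2.0 min |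
| teal | 15 mM | 7.50 mM | 0.300 mM | everything together in a closed stirred flask, run for 2.0 min | 2.0 min |
| blue | 15 mM (fed, over 1.00 min) | 7.50 mM | 0.300 mM | all but starting material at the start; starting material goes in evenly over 1.00 min, the run ends at 2.0 min | 2.0 min |

- theta (time / s: target / %): 15.0: 0; 30.0: 0.1; 40.0: 2.0; 60.0: 0; 80.0: 1.1
- alpha (time / s: target / %): 10.0: 0; 30.0: 1.1; 60.0: 2.1; 80.0: 2.6; 120: 5.4
- epsilon (time / s: target / %): 10.0: 1.1; 30.0: 0.7; 60.0: 4.3; 80.0: 9.5; 120: 49.1
- zeta (time / s: target / %): 10.0: 0.1; 30.0: 0.9; 60.0: 0; 80.0: 2.1; 120: 2.0

(standard deviation of a reading: 1 percentage point)

- the stated concentrations are those of everything mixed, before any reaction; amounts are the same in each set-up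
- the numbers in the tables scatter with a standard deviation of 1 percentage point
- the feed brings no volume worth counting
- the earlier runs were made in a closed, stirred flask

* the set-up with the highest amount of target at the outlet or at the end, in percent of the starting material put in ("none" if the first two lie within 2 percentage points) (red / violet / teal / blue / none)
* amount of target at the outlet or at the end, in percent of the starting material put in, red
* amount of target at the outlet or at the end, in percent of the starting material put in, violet
* amount of target at the outlet or at the end, in percent of the starting material put in, teal
* amount of target at the outlet or at the end, in percent of the starting material put in, blue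

Build the red tank up one process at a time; the reckoning here is my own. First take the main step by itself, with its rate going as starting material times reagent and scaled from the alpha reading of 2.1% at 60.0 s, a reading that carries a scatter of 1 percentage point. Over the 2.0 min that liquid spends in red on average, this gives

first round: 0.473 mM of target.

Now add the base. As I read alpha and epsilon, the steep rise begins near a target equal to the base charge, 2.00% of the starting material, so I count as self-feeding (autocatalysis) just the target above 0.300 mM, and the first round is more than that charge.

Next add the self-feeding. Epsilon's charged product, divided by the growth rate of that excess in epsilon between 60.0 s and 80.0 s and then by the mean time in red, gives the break-even product, meaning the starting material times reagent at which excess target in the tank just replaces itself: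

break-even product = 33.8 mM^2

Red's charged product, 112 mM^2, is more than this, so the target must consume its own feed until remaining starting material times remaining reagent equals the break-even product times target/(target − base charge). Set that fraction to one, then put the answer back in and go round again:

second round: 4.33 mM

third round: 4.15 mM, or 27.7% of the starting material.

The forecast chose red, with 6.5% for red, 2.2% for violet, 3.2% for teal and 2% for blue, and it judged “gain × residence time is about 1.1, right at ignition”.

    starting material + reagent + by-product → target + 2 by-product (k = 330 L² mol⁻² s⁻¹)
    starting material + reagent → target + by-product (k = 0.0260 L mol⁻¹ s⁻¹)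
    base + by-product ⇌ salt, settled at all times (K = 2.10 × 10⁵ L mol⁻¹)

Red gives 32.6%, against the forecast's 6.5%, and it is the best set-up, with teal at 2.83%, violet at 1.83% and blue at 1.83%. The red tank keeps 67.4% of its starting material with reagent at 2.61 mM, a product of 26.4 mM^2, which is less than the break-even product of 33.8 mM^2 read from epsilon. Over the same 2.0 min, teal's charged product is 3.32 break-even products, and a closed neighbour of teal with 19 mM of reagent has 8.42 and ends at 71.7%.

All runs are simulated with constants of no real substance, and the scatter is random.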